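The seven-membered carbocycle is cut between C1/C10 and C6/C7 (guaianolide numbering) into a C1–C5–C6 three-carbon unit and a C7–C8–C9–C10 four-carbon unit. The key step exploits the oxygen at C9 (a 2-silyloxydiene) and the vicinal C5/C6 oxygens (an α-silyloxy enal): a catalytic asymmetric Diels–Alder reaction followed in the same flask by a 1,2-shift of C7 onto the formyl carbon, a formal (4+3) cycloaddition that forms both bonds and sets C6, C7 and C10. Its precursors are an acyclic (2Z,4E)-3-silyloxydiene and 2-(triisopropylsilyloxy)acrolein; the C1 carbinol, crotonoyl group, tiglate and lactone follow by substrate control.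

Key step: step 7

Remark: ring atoms are numbered as in guaianolides (C1 carbinol carbon; C2–C4 and C15 crotonoyl; C5–C10 ring; C11–C13 lactone α-carbon, carbonyl and methyl; C14 methyl on C10), β is the ring face carrying C14, and compounds 1, 4, 7, 15 and 24 are taken as commercially available.

Step 1
Reactants: 1 methyl (S)-3-hydroxy-2-methylpropanoate
Product: 2 methyl (S)-3-[(tert-butyldimethylsilyl)oxy]-2-methylpropanoate
Conditions: TBSCl, imidazole, CH2Cl2, 0 °C → rt
Reagents that add atoms: tert-butyldimethylsilyl chloride, CC(C)(C)[Si](C)(C)Cl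
Why: Imidazole-promoted O-silylation (silyl ether formation) of the primary alcohol proceeds without touching the C11 stereocentre.

Step 2
Reactants: 2 methyl (S)-3-[(tert-butyldimethylsilyl)oxy]-2-methylpropanoate
Product: 3 (S)-3-[(tert-butyldimethylsilyl)oxy]-2-methylpropanal
Conditions: i-Bu2AlH (1.05 equiv), CH2Cl2, −78 °C; aqueous sodium potassium tartrate
Reagents that add atoms: none
Why: Partial ester reduction with i-Bu2AlH at −78 °C stops at the aluminium hemiacetal, which collapses to the aldehyde only on work-up, so the α-stereocentre is neither over-reduced nor epimerised.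

Step 3
Reactants: 3 (S)-3-[(tert-butyldimethylsilyl)oxy]-2-methylpropanal; 4 diethyl (2-oxobutyl)phosphonate
Product: 5 (R,E)-7-[(tert-butyldimethylsilyl)oxy]-6-methylhept-4-en-3-one
Conditions: Ba(OH)2·8H2O, THF/H2O (40:1), 0 °C → rt
Reagents that add atoms: none
Why: Horner–Wadsworth–Emmons olefination of the β-ketophosphonate under mild Ba(OH)2 activation should give the (E)-enone and spare the α-stereogenic aldehyde from epimerisation.

Step 4
Reactants: 5 (R,E)-7-[(tert-butyldimethylsilyl)oxy]-6-methylhept-4-en-3-one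
Product: 6 (2Z,4E,6R)-7-[(tert-butyldimethylsilyl)oxy]-6-methyl-3-[(triisopropylsilyl)oxy]hepta-2,4-diene
Conditions: TIPSOTf, Et3N, CH2Cl2, 0 °C
Reagents that add atoms: triisopropylsilyl trifluoromethanesulfonate, CC(C)[Si](OS(=O)(=O)C(F)(F)F)(C(C)C)C(C)C
Why: Soft enolisation (silyl triflate–amine silyl enol ether formation) removes an α′-hydrogen of the ethyl ketone rather than the γ-hydrogen at C11 and gives the preferred (Z)-enol ether, which places the C10 methyl on the outside of the s-cis diene.

Step 5
Reactants: 7 2,2-dimethyl-1,3-dioxan-5-one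
Product: 8 2,2-dimethyl-5-[(triisopropylsilyl)oxy]-4H-1,3-dioxine
Conditions: TIPSOTf, Et3N, CH2Cl2, 0 °C → rt
Reagents that add atoms: triisopropylsilyl trifluoromethanesulfonate, CC(C)[Si](OS(=O)(=O)C(F)(F)F)(C(C)C)C(C)C
Why: Silyl enol ether formation (silyl triflate–amine) on the symmetrical ketone gives the 4H-1,3-dioxine, a masked 2-silyloxy enal.

Step 6
Reactants: 8 2,2-dimethyl-5-[(triisopropylsilyl)oxy]-4H-1,3-dioxine
Product: 9 2-[(triisopropylsilyl)oxy]prop-2-enal
Conditions: toluene, 110 °C (sealed tube)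
Reagents that add atoms: none
Why: Thermal retro-hetero-Diels–Alder cycloreversion of the 4H-1,3-dioxine expels acetone and releases the 2-silyloxy enal, which is used directly.

Step 7
Reactants: 6 (2Z,4E,6R)-7-[(tert-butyldimethylsilyl)oxy]-6-methyl-3-[(triisopropylsilyl)oxy]hepta-2,4-diene; 9 2-[(triisopropylsilyl)oxy]prop-2-enal
Product: 11 cycloheptenone (C1H2; C5=O; 6β-OTIPS; 7β-[(11R)-CH(CH3)CH2OTBS]; C8=C9 enol ether with 9-OTIPS; 10β-CH3), via Diels–Alder adduct 10 (not isolated)
Conditions: 1-(2-methylphenyl)-3,3-diphenyltetrahydro-1H,3H-pyrrolo[1,2-c][1,3,2]oxazaborole·HN(SO2CF3)2 (20 mol %; catalyst enantiomer chosen for the 7R,10R product), CH2Cl2, −78 °C; then Me2AlCl (30 mol %), −78 → −20 °C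
Reagents that add atoms: none
Why: The oxazaborolidinium-activated enal undergoes an asynchronous exo-formyl Diels–Alder addition in which the nucleophilic diene terminus C10 bonds to the enal β-carbon (C1) and C7 to the α-carbon (C5), giving cyclohexene 10; the aluminium Lewis acid then triggers an α-ketol-type 1,2-shift of C7 from C5 to the formyl carbon (C6) with O→O silyl transfer, which forms the C6–C7 bond and the C5 ketone. The closest known reaction type is the Lewis-acid-induced tandem Diels–Alder/ring expansion of 2-(trialkylsilyloxy)acroleins with dienes, a formal (4+3) cycloaddition, including its enantioselective oxazaborolidinium-catalysed variant. The six-membered ring closes by suprafacial (4+2) cycloaddition and is enlarged to the seven-membered ring by a suprafacial 1,2-alkyl shift with retention at C7. C10 and C7 should become cis because both substituents are outside on the (2Z,4E)-diene, their absolute sense is set by the catalyst (C11 comes from ester 1), and C6 should be fixed cis to the C7 side chain by the exo-formyl adduct rearranging through the syn-periplanar O–C–C=O conformer needed for silyl transfer. The step needs C10→C1 regiochemistry, which the 3-silyloxy group secures by making C10 the nucleophilic terminus, and migration of C7 rather than C1, which is favoured because C7 is secondary and allylic to the enol ether whereas C1 is a primary methylene.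

Step 8
Reactants: 11 cycloheptenone (C1H2; C5=O; 6β-OTIPS; 7β side chain; 9-OTIPS enol ether; 10β-CH3)
Product: 13 1α-hydroxy ketone (1α-OH expected as major epimer; otherwise as 11), via potassium enolate 12 (not isolated)
Conditions: KN(SiMe3)2, THF, −78 °C; then 2-(phenylsulfonyl)-3-phenyloxaziridine, −78 °C; aqueous NH4Cl
Reagents that add atoms: 2-(phenylsulfonyl)-3-phenyloxaziridine, O=S(=O)(N1OC1c1ccccc1)c1ccccc1
Why: Kinetic deprotonation should occur at the C1 methylene rather than at the hindered, silyloxy-bearing C6 methine, and the enolate is hydroxylated by the N-sulfonyloxaziridine (enolate oxidation of the Davis type) from the open α-face; the configuration at C1 is irrelevant because it is oxidised next.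

Step 9
Reactants: 13 1α-hydroxy ketone
Product: 14 1,5-diketone (C1=O; C5=O; otherwise as 11)
Conditions: Dess–Martin periodinane, pyridine, CH2Cl2, 0 °C
Reagents that add atoms: none
Why: Dess–Martin oxidation converts the acyloin into the 1,2-diketone under buffered, non-enolising conditions that should leave the silyl enol ether and the C6 and C10 stereocentres intact.

Step 10
Reactants: 14 1,5-diketone; 15 (E)-but-2-enal
Product: 17 aldol adduct (1β-OH; 1α-[(E)-1-hydroxybut-2-enyl]; C5=O; C2 epimers), via samarium enediolate 16 (not isolated)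
Conditions: SmI2 (2.2 equiv), THF, −78 °C; then (E)-but-2-enal, −78 °C; aqueous NH4Cl
Reagents that add atoms: none
Why: Samarium diiodide-mediated reductive aldol of a 1,2-diketone: two-electron reduction gives the C1=C5 enediolate, which should attack the aldehyde through C1 (the terminus remote from the bulky C6 silyloxy group) from the α-face, opposite the β-oriented C10 methyl and C6 silyloxy groups, so that the C1 oxygen ends β and C5 reverts to the ketone, while the new C2 carbinol is an inconsequential epimer mixture.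

Step 11
Reactants: 17 aldol adduct
Product: 18 C2 triethylsilyl ether (1β-OH free; C5=O)
Conditions: TESCl, imidazole, CH2Cl2, −20 → 0 °C
Reagents that add atoms: chlorotriethylsilane, CC[Si](Cl)(CC)CC
Why: Silyl ether formation is selective for the secondary allylic C2 hydroxyl over the tertiary C1 hydroxyl, leaving the latter as the only group able to direct the following reduction.

Step 12
Reactants: 18 C2 triethylsilyl ether
Product: 19 1β,5α-diol (5α-OH; 1β-OH; 2-OTES; 6β-OTIPS; 9-OTIPS enol ether; 12-OTBS)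
Conditions: Me4NBH(OAc)3, MeCN/AcOH (1:1), −30 °C
Reagents that add atoms: none
Why: Hydroxyl-directed triacetoxyborohydride reduction (Evans–Saksena reduction): the C1 β-hydroxyl exchanges onto boron and delivers hydride intramolecularly to the β-face of the C5 ketone, which should give the trans-1,2-diol with the 5α-hydroxyl.

Step 13
Reactants: 19 1β,5α-diol
Product: 20 pentaol ketone (1β,2,5α,6β,12-pentahydroxy; C9=O; C2 epimers)
Conditions: HF·pyridine, pyridine, THF, 0 °C → rt
Reagents that add atoms: none
Why: Fluoride-mediated desilylation removes the three silyl ethers and hydrolyses the silyl enol ether to the C9 ketone, creating no new stereocentre.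

Step 14
Reactants: 20 pentaol ketone
Product: 21 crotonoyl tetraol (C2=O (E)-enone; 1β,5α,6β,12-tetrahydroxy; C9=O)
Conditions: MnO2 (excess), CH2Cl2, rt
Reagents that add atoms: none
Why: MnO2 oxidises only the allylic C2 carbinol (allylic alcohol oxidation), converging both C2 epimers into the (E)-enone and leaving the saturated primary and secondary alcohols untouched.

Step 15
Reactants: 21 crotonoyl tetraol
Product: 23 hydroxy lactone (cis-fused 12,6-olide; 1β-OH; 5α-OH; C9=O; 11R), via lactol 22 (not isolated)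
Conditions: TEMPO (2,2,6,6-tetramethylpiperidin-1-oxyl, 20 mol %), PhI(OAc)2 (2.5 equiv), CH2Cl2, rt
Reagents that add atoms: none
Why: Nitroxyl-catalysed oxidation (TEMPO/PhI(OAc)2 oxidative lactonisation) is selective for the primary alcohol; the aldehyde is trapped by the cis-disposed 6β-hydroxyl as a five-membered lactol that is oxidised on to the cis-fused γ-lactone, while the hindered secondary 5α-hydroxyl should survive.

Step 16
Reactants: 23 hydroxy lactone; 24 (E)-2-methylbut-2-enoyl chloride
Product: 25 5α-tiglate (1β-OH; C9=O; cis-fused 12,6-olide)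
Conditions: DMAP (4-dimethylaminopyridine), pyridine, CH2Cl2, 0 °C → rt
Reagents that add atoms: none
Why: DMAP-catalysed acylation (nucleophilic catalysis with an acid chloride) esterifies the only secondary hydroxyl, the tertiary C1 hydroxyl being inert, and the (E)-configured tigloyl group is the stable isomer.

Step 17
Reactants: 25 5α-tiglate
Product: 26 (3R,3aS,5R,6S,7S,8S,8aR)-7-[(E)-but-2-enoyl]-5,7-dihydroxy-3,6-dimethyl-2-oxooctahydro-2H-cyclohepta[b]furan-8-yl (E)-2-methylbut-2-enoate (CNP0183494.2)
Conditions: Me4NBH(OAc)3, MeCN/AcOH (1:1), −30 °C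
Reagents that add atoms: none
Why: Evans–Saksena hydroxyl-directed reduction of the β-hydroxy ketone: the C1 β-hydroxyl delivers hydride to the β-face of C9 through a six-membered transition state, which should give the anti-1,3-diol (9α-hydroxyl), while the conjugated crotonoyl carbonyl, the tiglate and the lactone are much less reactive toward this mild reagent.

Compound list
1 | methyl (S)-3-hydroxy-2-methylpropanoate | COC(=O)[C@@H](C)CO | starting material
2 | methyl (S)-3-[(tert-butyldimethylsilyl)oxy]-2-methylpropanoate | COC(=O)[C@@H](C)CO[Si](C)(C)C(C)(C)C | intermediate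
3 | (S)-3-[(tert-butyldimethylsilyl)oxy]-2-methylpropanal | O=C[C@@H](C)CO[Si](C)(C)C(C)(C)C | intermediate
4 | diethyl (2-oxobutyl)phosphonate | CCC(=O)CP(=O)(OCC)OCC | starting material
5 | (R,E)-7-[(tert-butyldimethylsilyl)oxy]-6-methylhept-4-en-3-one | CCC(=O)/C=C/[C@@H](C)CO[Si](C)(C)C(C)(C)C | intermediate
6 | (2Z,4E,6R)-7-[(tert-butyldimethylsilyl)oxy]-6-methyl-3-[(triisopropylsilyl)oxy]hepta-2,4-diene | C/C=C(O[Si](C(C)C)(C(C)C)C(C)C)/C=C/[C@@H](C)CO[Si](C)(C)C(C)(C)C | intermediate
7 | 2,2-dimethyl-1,3-dioxan-5-one | CC1(C)OCC(=O)CO1 | starting material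
8 | 2,2-dimethyl-5-[(triisopropylsilyl)oxy]-4H-1,3-dioxine | CC1(C)OCC(O[Si](C(C)C)(C(C)C)C(C)C)=CO1 | intermediate
9 | 2-[(triisopropylsilyl)oxy]prop-2-enal | C=C(O[Si](C(C)C)(C(C)C)C(C)C)C=O | intermediate
10 | Diels–Alder adduct (not isolated): 5-methyl-2-[(2R)-1-(tert-butyldimethylsilyloxy)propan-2-yl]-1,4-bis(triisopropylsilyloxy)cyclohex-3-ene-1-carbaldehyde; 1-silyloxy, 2-side chain and 5-methyl mutually cis, formyl trans to them | O=C[C@]1(O[Si](C(C)C)(C(C)C)C(C)C)C[C@@H](C)C(O[Si](C(C)C)(C(C)C)C(C)C)=C[C@H]1[C@@H](C)CO[Si](C)(C)C(C)(C)C | intermediate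
11 | 6-methyl-3-[(2R)-1-(tert-butyldimethylsilyloxy)propan-2-yl]-2,5-bis(triisopropylsilyloxy)cyclohept-4-en-1-one; 2-silyloxy, 3-side chain and 6-methyl all cis (guaianolide positions: C5 ketone, 6β-OTIPS, 7β side chain, 10β-CH3) | C1[C@@H](C)C(O[Si](C(C)C)(C(C)C)C(C)C)=C[C@@H]([C@@H](C)CO[Si](C)(C)C(C)(C)C)[C@@H](O[Si](C(C)C)(C(C)C)C(C)C)C1=O | intermediate
12 | potassium C1=C5 enolate of 11 (not isolated) | [K+].[O-]C1=C[C@@H](C)C(O[Si](C(C)C)(C(C)C)C(C)C)=C[C@@H]([C@@H](C)CO[Si](C)(C)C(C)(C)C)[C@H]1O[Si](C(C)C)(C(C)C)C(C)C | intermediate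
13 | 1α-hydroxy derivative of 11 (hydroxyl on C1, trans to the C10 methyl; C5 ketone) | O[C@@H]1[C@@H](C)C(O[Si](C(C)C)(C(C)C)C(C)C)=C[C@@H]([C@@H](C)CO[Si](C)(C)C(C)(C)C)[C@@H](O[Si](C(C)C)(C(C)C)C(C)C)C1=O | intermediate
14 | 1,5-diketone (C1 and C5 carbonyls; 6β-OTIPS; 7β side chain; 9-OTIPS enol ether; 10β-CH3) | O=C1[C@@H](C)C(O[Si](C(C)C)(C(C)C)C(C)C)=C[C@@H]([C@@H](C)CO[Si](C)(C)C(C)(C)C)[C@@H](O[Si](C(C)C)(C(C)C)C(C)C)C1=O | intermediate
15 | (E)-but-2-enal | C/C=C/C=O | starting material
16 | bis(diiodosamarium) C1=C5 enediolate of 14 (trivalent samarium; not isolated) | [O-]C=1[C@@H](C)C(O[Si](C(C)C)(C(C)C)C(C)C)=C[C@@H]([C@@H](C)CO[Si](C)(C)C(C)(C)C)[C@@H](O[Si](C(C)C)(C(C)C)C(C)C)C=1[O-].[Sm+3].[Sm+3].[I-].[I-].[I-].[I-] | intermediate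
17 | aldol adduct: 1β-hydroxy-1α-[(E)-1-hydroxybut-2-enyl] C5 ketone (C2 epimers; other groups as 11) | C/C=C/C(O)[C@]1(O)[C@@H](C)C(O[Si](C(C)C)(C(C)C)C(C)C)=C[C@@H]([C@@H](C)CO[Si](C)(C)C(C)(C)C)[C@@H](O[Si](C(C)C)(C(C)C)C(C)C)C1=O | intermediate
18 | C2 triethylsilyl ether of 17 | C/C=C/C(O[Si](CC)(CC)CC)[C@]1(O)[C@@H](C)C(O[Si](C(C)C)(C(C)C)C(C)C)=C[C@@H]([C@@H](C)CO[Si](C)(C)C(C)(C)C)[C@@H](O[Si](C(C)C)(C(C)C)C(C)C)C1=O | intermediate
19 | 1β,5α-diol (2-OTES; 6β-OTIPS; 9-OTIPS enol ether; 12-OTBS) | C/C=C/C(O[Si](CC)(CC)CC)[C@]1(O)[C@@H](C)C(O[Si](C(C)C)(C(C)C)C(C)C)=C[C@@H]([C@@H](C)CO[Si](C)(C)C(C)(C)C)[C@@H](O[Si](C(C)C)(C(C)C)C(C)C)[C@@H]1O | intermediate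
20 | pentaol ketone: 1β,2,5α,6β,12-pentahydroxy C9 ketone (C2 epimers) | C/C=C/C(O)[C@]1(O)[C@@H](C)C(=O)C[C@@H]([C@@H](C)CO)[C@@H](O)[C@@H]1O | intermediate
21 | crotonoyl tetraol: 1β,5α,6β,12-tetrahydroxy C2-oxo (E)-enone, C9 ketone | C/C=C/C(=O)[C@]1(O)[C@@H](C)C(=O)C[C@@H]([C@@H](C)CO)[C@@H](O)[C@@H]1O | intermediate
22 | lactol (C12 hemiacetal closed onto O6; not isolated) | C/C=C/C(=O)[C@]1(O)[C@@H](C)C(=O)C[C@@H]2[C@@H](OC(O)[C@@H]2C)[C@@H]1O | intermediate
23 | hydroxy lactone: cis-fused 12,6-olide with 1β-OH, 5α-OH, C9 ketone, 11R | C/C=C/C(=O)[C@]1(O)[C@@H](C)C(=O)C[C@@H]2[C@@H](OC(=O)[C@@H]2C)[C@@H]1O | intermediate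
24 | (E)-2-methylbut-2-enoyl chloride (tigloyl chloride) | ClC(=O)/C(C)=C/C | starting material
25 | 5α-tiglate of 23 (C9 ketone) | C/C=C/C(=O)[C@]1(O)[C@@H](C)C(=O)C[C@@H]2[C@@H](OC(=O)[C@@H]2C)[C@@H]1OC(=O)/C(C)=C/C | intermediate
26 | (3R,3aS,5R,6S,7S,8S,8aR)-7-[(E)-but-2-enoyl]-5,7-dihydroxy-3,6-dimethyl-2-oxooctahydro-2H-cyclohepta[b]furan-8-yl (E)-2-methylbut-2-enoate | C/C=C/C(=O)[C@]1(O)[C@@H](C)[C@H](O)C[C@@H]2[C@@H](OC(=O)[C@@H]2C)[C@@H]1OC(=O)/C(C)=C/C | target

Total step count: 17. Longest linear sequence: 15 steps (steps 1–4 and 7–17).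

Steps most likely to fail

Step 7. The Lewis acids may strip or ionise the two silyl enol ether units before cycloaddition. The reaction may also stop after a stepwise Mukaiyama–Michael addition, C1 may migrate instead of C7, or the facial and C6 selectivity may erode. The fallback sets out from 6 and uses a direct oxyallyl-cation (4+3) cycloaddition: 1-chloro-3-[(triisopropylsilyl)oxy]propan-2-one F1 (from silylation of 1-chloro-3-hydroxypropan-2-one) is ionised with Et3N and LiClO4 in Et2O, and the resulting 1-silyloxy-2-oxyallyl cation is trapped by 6. The more electrophilic methylene terminus should bond to C10. The fallback returns to the route at 11 after chromatographic removal of minor diastereomers, with absolute control then resting on the C11 stereocentre.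

Step 10. The samarium enediolate may expel the C6 silyloxy group by β-elimination, crotonaldehyde may be reduced instead of attacked, or the C–C bond may form at C5 rather than C1. The fallback sets out from 14: reductive silylation with Zn and Me3SiCl in THF gives the 1,5-bis(trimethylsilyloxy) enediol ether F2, which undergoes a BF3·OEt2-promoted Mukaiyama aldol addition to 15 in CH2Cl2 at −78 °C. Mild acidic work-up removes the trimethylsilyl groups and returns to the route at 17.

Step 17. The C1 hydroxyl may also direct 1,2-reduction of the neighbouring crotonoyl carbonyl, giving mixtures. The fallback sets out from 25: deliberate exhaustive directed reduction (excess Me4NBH(OAc)3, −20 → 0 °C) of both the C9 and C2 carbonyls gives the tetraol F3 as C2 epimers. MnO2 in CH2Cl2 then reoxidises only the allylic C2 carbinol, which returns to the route at 26.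

Further compounds
F1 | step 7 | 1-chloro-3-[(triisopropylsilyl)oxy]propan-2-one | CC(C)[Si](OCC(=O)CCl)(C(C)C)C(C)C
F2 | step 10 | 1,5-bis(trimethylsilyloxy) C1=C5 enediol ether of 14 | C[Si](C)(C)OC=1[C@@H](C)C(O[Si](C(C)C)(C(C)C)C(C)C)=C[C@@H]([C@@H](C)CO[Si](C)(C)C(C)(C)C)[C@@H](O[Si](C(C)C)(C(C)C)C(C)C)C=1O[Si](C)(C)C
F3 | step 17 | 2-hydroxy analogue of 26 (C2 carbinol epimers; 1β,9α-dihydroxy; 5α-tiglate; 12,6-olide) | C/C=C/C(O)[C@]1(O)[C@@H](C)[C@H](O)C[C@@H]2[C@@H](OC(=O)[C@@H]2C)[C@@H]1OC(=O)/C(C)=C/C
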